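## The problem

Compound 33 is a dearomatised acylphloroglucinol. A cyclohexadienone (ring A; C4a, C5, C6, C7, C8, C8a in chromene numbering) is fused along C4a–C8a to a trans-2,3-dimethyl-2,3-dihydropyran-4-one (ring B; O1, C2, C3, C4). C8 carries a 1-phenyl-2-carboxyethyl branch, and the sp3 carbon C6 carries a prenyl group and, through one CH2, a cyclobutane (ring C; C1'' bears the CH2 link, C2'' is CMe2, C3'' bears isopropenyl, C4'' is CH2).

The six stereocentres form four islands insulated from one another by CH2 or sp2 linkers: C1''/C3'' (cis), C6, C2/C3 (trans) and the benzylic carbon. Stereochemical information can be relayed only inside an island: C1'' can steer a hydrogenation that sets C3'', and C2 can steer an alkylation that sets C3 (trans is also the stable arrangement). The remaining configurations must come from a reagent or the chiral pool, and the islands must be joined as single enantiomers.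

C6 is stereogenic only because its two carbonyl neighbours differ (C5 is the enol carbon next to acylated C4a, C7 the ketone next to C8). Ring A must therefore be built from a C6 unit whose two carbonyl arms are already different.

The molecule will not survive rough treatment. Acid closes the C5 enol onto the prenyl group and attacks the isopropenyl group. Hydrogenation and hydroboration are excluded once the alkenes are present. Strong base with heat can open ring B by β-elimination of O1 (a vinylogous carboxylate) and scramble C2/C3.

The feature that invites the key step lies in ring C. The CMe2 carbon C2'' sits between C1'' and C3'', and C4'' is an unsubstituted CH2. This is the pattern left when a dimethylketene equivalent adds across a terminal alkene (C1''–C2'' and C3''–C4'' formed). The former ketene carbon C3'' emerges as a carbonyl that can later become the isopropenyl-bearing centre.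

## Retrosynthesis

**C8–benzylic bond.** Acid 33 is taken back to aldehyde 32, and the bond from C8 to the benzylic carbon is cut to give the C8-unsubstituted core 30 and cinnamaldehyde 31. C8 is the only nucleophilic carbon of 30. The benzylic centre is remote from all others, so it needs catalyst control, which iminium activation of an enal supplies. The neighbouring option, carrying a 3-phenylglutarate unit through the ring construction, would make the ring-closing carbanion a hindered secondary one and would need an ester protecting group. The cut removes nine carbons and one stereocentre. The forward reaction must be C-selective and must tolerate a free enol and two alkenes.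

**C7–C8 bond.** Ring A of 30 is opened to acyl-dihydropyranone 29: a Claisen (Dieckmann) condensation of the 6-methyl group onto the methyl ester at the quaternary carbon. Cutting C4a–C5 instead would ask the α-carbon of a vinylogous ester to be acylated by a neopentyl acyl donor. With C7–C8 last, the nucleophile is the most acidic site of 29 and the product is held as its vinylogous-acid anion. The precursor has one ring fewer, and its C6 carbon is that of an α,α-dialkyl β-keto ester whose arms (ester to C7, ketone to C5) are inherently different.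

**O1–C8a and C4a–C8a bonds.** Ring B of 29 is opened at the enol-ether bond to δ-hydroxy triketone 28, unmasked from silyl ether 27. The acetyl group (C8a and the future C8) is then removed from C4a to leave β-diketone 26. Introducing the acetyl group last means the only acidic C–H is at C4a. In the ring closure the hydroxyl then chooses between a methyl ketone and a ketone buried beside the quaternary carbon.

**C4–C4a bond.** β-Diketone 26 comes from aldol adduct 25, and 25 from the lithium enolate of methyl ketone 20 and aldehyde 24. Ketone 20 can enolise in one direction only. A direct acylation would save a step but risks O-acylation and epimerisation of the α-centre of the acyl donor; an aldol reaction at low temperature does neither.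

**Ring-B stereocentres.** Aldehyde 24 is traced through silyl ether 23 to anti hydroxy ester 22, made from commercial (R)-hydroxy ester 21 by Fráter–Seebach methylation. C2 comes from the chiral pool and controls C3.

**C6.** The C6–prenyl bond of 20 is cut: the reactive allylic bromide 18 is introduced last, onto the valine-derived enamine 17 (via imine 19), so that a chelated, configurationally defined enolate equivalent decides the face. Enamine 17 comes from β-keto ester 15 and valinate 16, and 15 from acetoacetate 14 and iodide 13. Desymmetrising a dialkyl malonate would mean telling a prenyl arm from a cyclobutylmethyl arm with no predictable method. The β-keto ester has the two arms different from the outset.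

**Ring C functional groups.** Iodide 13 comes from alcohol 12, and the isopropenyl group from methyl ketone 11 by methylenation. The cis relationship comes from hydrogenation of enone 10, where C1'' sets C3'' and the benzyl ether falls off in the same operation. The acetyl group comes from enol triflate 8 through ethoxydiene 9, and 8 from ketone 7. The carbonyl carbon of 7 is the handle that becomes C3''.

**Ring C (key cut).** C1''–C2'' and C3''–C4'' of 7 are cut to amide 3 (as keteniminium ion 5, closing through iminium salt 6) and allyl benzyl ether 4. This pair of bonds, unlike the other pair, gives an achiral alkene and a carboxylic acid derivative that can carry a chiral amine. Amide 3 is made from acid chloride 1 and amine 2. The forward reaction must give the 2,2-dimethyl-3-substituted regiochemistry and one enantiomer.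

## Roads not taken

**Alternative 1:** The cut is in ring B at O1–C2 and C2–C3.
- Forward step: acetaldehyde A2, bound to a chiral Lewis acid of trivalent chromium (a Schiff-base CrCl complex), adds across the 2-methoxy-4-silyloxy diene A1. Acidic unmasking eliminates methanol and, with epimerisation at C3, gives trans pyranone A3.
- Merits: both ring-B centres and the heterocycle arise in one catalytic asymmetric operation from achiral materials, and the ring oxygen is placed unambiguously.
- Weak points: the diene terminus that bonds to oxygen is fully substituted, which lowers reactivity. The kinetic adduct is expected to be cis, so the trans relationship rests on a later equilibration. A3 can enter the core only by deprotonation of its 6-methyl group in competition with the C3–H next to the carbonyl. The step does nothing for ring C or C6, where precedent is thinnest.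
- Comparison: in reagent economy this road is better (a catalyst instead of the stoichiometric auxiliary 2), and it is as short as steps 11–13. The chosen plan sets against it an open-chain ring-B precursor (24) that is joined by an aldol reaction to a ketone (20) with a single enolisation site, and a key step spent on the four-membered ring.

**Alternative 2:** The cut is in ring C at C1''–C4'' and C2''–C3'', the other pair of ring bonds.
- Forward step: sensitised irradiation of diprenylmalonate A4 with isoprene A5. The triplet diene adds through its vinyl group across one prenyl alkene to give A6, which already holds the isopropenyl group, the CH2 link and the malonate.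
- Merits: one step from two commodity chemicals to a compound at the stage the chosen plan reaches only after about eight steps, with no protecting group and no change of oxidation level.
- Weak points: the 1,4-biradical path secures neither the cis relationship nor the regiochemistry. Either double bond of the diene can react, triplet dienes mainly dimerise, and an unactivated trisubstituted alkene is a poor trap. The second prenyl group competes. The product is racemic, so every later stereocentre doubles the number of isomers. The malonate carbon of A6 still has two identical esters to be told apart.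
- Comparison: in step count this road wins clearly. The chosen plan sets against it regiochemistry fixed by cation stability, an auxiliary that gives one enantiomer, a cis relationship installed separately by face-selective hydrogenation, and a β-keto ester instead of a malonate at C6.

**Alternative 3:** The cut is in ring A at C7–C8 and C4a–C5.
- Forward step: the extended enolate of pyranone A3 is acylated at its 6-methyl carbon by acid chloride A7, and C5 of the pyranone then condenses with the remaining methyl ester. This gives core A8, the same compound as 30.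
- Merits: a convergent two-bond annulation. Ring B arrives intact, so no choice between carbonyl groups arises when the heterocycle forms, which is a real advantage over step 17. The fragment-to-core distance is two steps instead of five.
- Weak points: A3 must lose a proton from the 6-methyl group, although the kinetically preferred site of such vinylogous esters is C3–H, whose enolate would epimerise C3 or expel O1. C- versus O-acylation by a neopentyl acid chloride is uncertain. A7 needs a malonate whose carboxyl groups are differentiated with defined configuration at a carbon bearing two similar alkyl chains, for which no predictable method exists.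
- Comparison: the chosen plan reaches the same core by the same kind of Claisen chemistry but orders it so that each enolisation is unambiguous. C4a–C5 is present from the start as the acetyl group of a β-keto ester, which also lets a known auxiliary set C6, and C7–C8 is closed last from the most acidic site of 29. The price is a longer linear sequence and the regiochemical question of step 17.

Key step: step 2

Assumption: the absolute sense of the three reagent-controlled steps (auxiliary 2 in step 2, valinate 16 in step 10, the prolinol catalyst in step 19) is assigned from the accepted transition-state models and is checked at the first chiral product; the commercial antipode of the controller would be used, with no other change, if the sense proved opposite.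

## Route

Step 1
Reactants: 1 isobutyryl chloride; 2 (2R,5R)-2,5-dimethylpyrrolidine
Product: 3 1-[(2R,5R)-2,5-dimethylpyrrolidin-1-yl]-2-methylpropan-1-one
Conditions: aq. NaOH (2 M), CH2Cl2, 0 °C to rt
Reagents that add atoms: none
Why: Schotten–Baumann N-acylation of a secondary amine; the two stereocentres of 2 are not touched.

Step 2
Reactants: 3 1-[(2R,5R)-2,5-dimethylpyrrolidin-1-yl]-2-methylpropan-1-one; 4 allyl benzyl ether
Product: 7 (3S)-3-[(benzyloxy)methyl]-2,2-dimethylcyclobutan-1-one, via keteniminium triflate 5 (not isolated), via cyclobutaniminium triflate 6 (not isolated)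
Conditions: Tf2O (1.1 equiv), 2,4,6-collidine (1.2 equiv), ClCH2CH2Cl, −15 °C to rt; 4 (3 equiv), 80 °C; then H2O, 60 °C
Reagents that add atoms: water, O
Why: Triflic anhydride sulfonylates the amide oxygen and collidine removes the α-hydrogen, giving the tetrasubstituted keteniminium ion 5. The terminal CH2 of 4 attacks the sp iminium carbon (C3''–C4'' bond) and the secondary cation developing at the internal alkene carbon is captured by the methyl-bearing enamine carbon (C1''–C2'' bond); ring C thus closes in the second event of a polar, asynchronous [2+2] addition, by collapse of a 1,4-dipolar intermediate. The closest known reaction type is the [2+2] cycloaddition of chiral keteniminium salts with unactivated terminal alkenes to give 2,2-dimethylcyclobutanones. Regiochemistry follows cation stability, which places CMe2 beside the carbon carrying CH2OBn. The one new stereocentre (C1'', S in 7) is controlled by the C2-symmetric pyrrolidine: the two faces of the iminium carbon are equivalent by symmetry, and one enantioface of the alkene is disfavoured because its CH2OBn arm meets the pyrrolidine methyl group flanking the site of ring closure. Water hydrolyses iminium salt 6 to ketone 7 and returns amine 2. The step needs enantioface selection on a monosubstituted alkene, which only the auxiliary provides, and chemoselection for the alkene over the ether oxygen and arene of 4, which rests on the π-nucleophilicity of the terminal alkene and on the excess of 4.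

Step 3
Reactants: 7 (3S)-3-[(benzyloxy)methyl]-2,2-dimethylcyclobutan-1-one
Product: 8 (3S)-3-[(benzyloxy)methyl]-4,4-dimethylcyclobut-1-en-1-yl trifluoromethanesulfonate
Conditions: KN(SiMe3)2, THF, −78 °C; PhNTf2, −78 to 0 °C
Reagents that add atoms: N-phenylbis(trifluoromethanesulfonimide), O=S(=O)(N(c1ccccc1)S(=O)(=O)C(F)(F)F)C(F)(F)F
Why: Enol triflate formation; only the CH2 side of the ketone can enolise (the other α-carbon is quaternary), so one regioisomer forms, and the stereocentre is β to the carbonyl and cannot epimerise.

Step 4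
Reactants: 8 (3S)-3-[(benzyloxy)methyl]-4,4-dimethylcyclobut-1-en-1-yl trifluoromethanesulfonate
Product: 10 1-{(3S)-3-[(benzyloxy)methyl]-4,4-dimethylcyclobut-1-en-1-yl}ethan-1-one, via ethoxydiene 9 (not isolated)
Conditions: tributyl(1-ethoxyvinyl)stannane, Pd(PPh3)4 (5 mol %), LiCl, THF, 65 °C; then 1 M HCl, rt
Reagents that add atoms: tributyl(1-ethoxyvinyl)stannane, CCCC[Sn](CCCC)(CCCC)C(=C)OCC; water, O
Why: Stille coupling of an enol triflate with an α-alkoxyvinylstannane (zerovalent palladium inserts into the C–OTf bond, chloride assists transmetalation), then hydrolysis of the enol ether; this is the standard acetyl-anion equivalent and gives the conjugated enone.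

Step 5
Reactants: 10 1-{(3S)-3-[(benzyloxy)methyl]-4,4-dimethylcyclobut-1-en-1-yl}ethan-1-one
Product: 11 1-[(1R,3S)-3-(hydroxymethyl)-2,2-dimethylcyclobutyl]ethan-1-one
Conditions: H2 (1 atm), Pd/C (10 wt %), EtOH, rt
Reagents that add atoms: none
Why: Heterogeneous syn-hydrogenation delivers hydrogen to the ring face opposite the CH2OBn group, so the acetyl group ends cis to it (C3'' set by C1''); continued hydrogenolysis removes the benzyl group in the same operation, and a dialkyl ketone is not reduced under these conditions.

Step 6
Reactants: 11 1-[(1R,3S)-3-(hydroxymethyl)-2,2-dimethylcyclobutyl]ethan-1-one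
Product: 12 [(1S,3S)-2,2-dimethyl-3-(prop-1-en-2-yl)cyclobutyl]methanol
Conditions: Ph3PCH3Br, KOtBu (3 equiv each), THF, 0 °C to rt
Reagents that add atoms: methyltriphenylphosphonium bromide, C[P+](c1ccccc1)(c1ccccc1)c1ccccc1.[Br-]
Why: Wittig methylenation of a methyl ketone; the unhindered ylide adds faster than it enolises the ketone, so the cis relationship should be kept, and the free hydroxyl only consumes one equivalent of base.

Step 7
Reactants: 12 [(1S,3S)-2,2-dimethyl-3-(prop-1-en-2-yl)cyclobutyl]methanol
Product: 13 (1S,3S)-1-(iodomethyl)-2,2-dimethyl-3-(prop-1-en-2-yl)cyclobutane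
Conditions: I2, PPh3, imidazole, CH2Cl2, 0 °C
Reagents that add atoms: iodine, [I][I]
Why: Appel-type iodination of a primary alcohol under neutral conditions that leave the 1,1-disubstituted alkene alone; substitution at a CH2 carbon has no stereochemical consequence.

Step 8
Reactants: 13 (1S,3S)-1-(iodomethyl)-2,2-dimethyl-3-(prop-1-en-2-yl)cyclobutane; 14 methyl acetoacetate
Product: 15 methyl 2-{[(1R,3S)-2,2-dimethyl-3-(prop-1-en-2-yl)cyclobutyl]methyl}-3-oxobutanoate (both epimers at C2)
Conditions: NaH, 14 (3 equiv), DMF, 0 °C; 13, 60 °C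
Reagents that add atoms: none
Why: Acetoacetic ester C-alkylation (SN2) by a primary iodide; excess enolate suppresses dialkylation, and the labile α-centre does not matter because it becomes sp2 in step 9.

Step 9
Reactants: 15 methyl 2-{[(1R,3S)-2,2-dimethyl-3-(prop-1-en-2-yl)cyclobutyl]methyl}-3-oxobutanoate; 16 tert-butyl D-valinate
Product: 17 methyl (2Z)-3-{[(2R)-1-tert-butoxy-3-methyl-1-oxobutan-2-yl]amino}-2-{[(1R,3S)-2,2-dimethyl-3-(prop-1-en-2-yl)cyclobutyl]methyl}but-2-enoate
Conditions: AcOH (cat.), 4 Å molecular sieves, toluene, 80 °C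
Reagents that add atoms: none
Why: Condensation of a β-keto ester with a primary amine gives the hydrogen-bonded (Z)-enamino ester; the weak acid catalyst does not protonate the isopropenyl group.

Step 10
Reactants: 17 methyl (2Z)-3-{[(2R)-1-tert-butoxy-3-methyl-1-oxobutan-2-yl]amino}-2-{[(1R,3S)-2,2-dimethyl-3-(prop-1-en-2-yl)cyclobutyl]methyl}but-2-enoate; 18 prenyl bromide
Product: 20 methyl (2R)-2-acetyl-2-{[(1R,3S)-2,2-dimethyl-3-(prop-1-en-2-yl)cyclobutyl]methyl}-5-methylhex-4-enoate, via imino ester 19 (not isolated)
Conditions: LiN(iPr)2, toluene–THF, −78 °C; 18, −78 to −40 °C; then aq. citric acid, rt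
Reagents that add atoms: water, O
Why: Auxiliary-controlled alkylation of a lithiated valine enamine of an α-alkyl β-keto ester: lithium is held by the nitrogen, the ester-enolate oxygen and the valinate carbonyl in a rigid chelate, and with the weak ligand THF the allylic bromide is delivered from the lithium-bearing face opposite the isopropyl group, which for the D-valinate should give the R quaternary centre; mild acid hydrolyses imine 19 and returns 16.

Step 11
Reactants: 21 methyl (3R)-3-hydroxybutanoate
Product: 22 methyl (2R,3R)-3-hydroxy-2-methylbutanoate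
Conditions: LiN(iPr)2 (2.2 equiv), THF, −78 to −20 °C; MeI, DMPU, −78 to 0 °C
Reagents that add atoms: iodomethane, IC
Why: Fráter–Seebach alkylation; the chelated alkoxide enolate is methylated on the face away from the C3 methyl group, which gives the anti (2R,3R) product.

Step 12
Reactants: 22 methyl (2R,3R)-3-hydroxy-2-methylbutanoate
Product: 23 methyl (2R,3R)-3-[(tert-butyldimethylsilyl)oxy]-2-methylbutanoate
Conditions: TBSCl, imidazole, DMF, rt
Reagents that add atoms: tert-butyldimethylsilyl chloride, CC(C)(C)[Si](C)(C)Cl
Why: Standard silylation of a secondary alcohol; the silyl ether survives enolate, oxidation and magnesium-enolate conditions and is removed by fluoride without strong acid.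

Step 13
Reactants: 23 methyl (2R,3R)-3-[(tert-butyldimethylsilyl)oxy]-2-methylbutanoate
Product: 24 (2R,3R)-3-[(tert-butyldimethylsilyl)oxy]-2-methylbutanal
Conditions: iBu2AlH (1.05 equiv), CH2Cl2, −78 °C; aq. potassium sodium tartrate
Reagents that add atoms: none
Why: Partial reduction of an ester through the aluminium hemiacetal that is stable at −78 °C; the aldehyde is used crude to avoid epimerisation of its α-centre.

Step 14
Reactants: 20 methyl (2R)-2-acetyl-2-{[(1R,3S)-2,2-dimethyl-3-(prop-1-en-2-yl)cyclobutyl]methyl}-5-methylhex-4-enoate; 24 (2R,3R)-3-[(tert-butyldimethylsilyl)oxy]-2-methylbutanal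
Product: 25 methyl (2R)-2-{(4S,5R)-5-[(tert-butyldimethylsilyl)oxy]-3-hydroxy-4-methylhexanoyl}-2-{[(1R,3S)-2,2-dimethyl-3-(prop-1-en-2-yl)cyclobutyl]methyl}-5-methylhex-4-enoate (both epimers at the carbinol carbon)
Conditions: LiN(iPr)2, THF, −78 °C; 24, −78 °C; AcOH quench at −78 °C
Reagents that add atoms: none
Why: Aldol addition of a regiodefined lithium enolate (20 has α-hydrogens only on the acetyl methyl); the new carbinol centre is removed in step 15, and the cold acidic quench keeps the aldolate from lactonising onto the neighbouring ester.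

Step 15
Reactants: 25 methyl (2R)-2-{(4S,5R)-5-[(tert-butyldimethylsilyl)oxy]-3-hydroxy-4-methylhexanoyl}-2-{[(1R,3S)-2,2-dimethyl-3-(prop-1-en-2-yl)cyclobutyl]methyl}-5-methylhex-4-enoate
Product: 26 methyl (2R)-2-{(4R,5R)-5-[(tert-butyldimethylsilyl)oxy]-4-methyl-3-oxohexanoyl}-2-{[(1R,3S)-2,2-dimethyl-3-(prop-1-en-2-yl)cyclobutyl]methyl}-5-methylhex-4-enoate
Conditions: Dess–Martin periodinane (1.2 equiv), CH2Cl2, 0 °C to rt
Reagents that add atoms: none
Why: Dess–Martin oxidation of a β-hydroxy ketone to the β-diketone under non-basic conditions that spare both alkenes, the silyl ether and the α-methyl stereocentre.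

Step 16
Reactants: 26 methyl (2R)-2-{(4R,5R)-5-[(tert-butyldimethylsilyl)oxy]-4-methyl-3-oxohexanoyl}-2-{[(1R,3S)-2,2-dimethyl-3-(prop-1-en-2-yl)cyclobutyl]methyl}-5-methylhex-4-enoate
Product: 27 methyl (2R)-2-{(4R,5R)-2-acetyl-5-[(tert-butyldimethylsilyl)oxy]-4-methyl-3-oxohexanoyl}-2-{[(1R,3S)-2,2-dimethyl-3-(prop-1-en-2-yl)cyclobutyl]methyl}-5-methylhex-4-enoate (drawn as the triketone; enolised in solution)
Conditions: MgCl2, pyridine, CH2Cl2, 0 °C; AcCl, 0 °C to rt
Reagents that add atoms: acetyl chloride, CC(Cl)=O
Why: C-acylation of the magnesium chelate of a β-diketone by an acid chloride; chelation directs the acyl group to the central carbon (C4a), and the weak base enolises nothing else.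

Step 17
Reactants: 27 methyl (2R)-2-{(4R,5R)-2-acetyl-5-[(tert-butyldimethylsilyl)oxy]-4-methyl-3-oxohexanoyl}-2-{[(1R,3S)-2,2-dimethyl-3-(prop-1-en-2-yl)cyclobutyl]methyl}-5-methylhex-4-enoate
Product: 29 methyl (2R)-2-{[(1R,3S)-2,2-dimethyl-3-(prop-1-en-2-yl)cyclobutyl]methyl}-5-methyl-2-[(2R,3R)-2,3,6-trimethyl-4-oxo-3,4-dihydro-2H-pyran-5-carbonyl]hex-4-enoate, via hydroxy triketone 28 (not isolated)
Conditions: HF·pyridine, THF, 0 °C to rt; then PPTS (cat.), 4 Å molecular sieves, CH2Cl2, rt
Reagents that add atoms: none
Why: Desilylation followed by cyclodehydration of a δ-hydroxy β-diketone to a 2,3-dihydropyran-4-one: the hydroxyl should add to the acetyl carbonyl rather than to the ketone beside the quaternary carbon, and loss of water gives ring B; the anti centres from 22 become the trans-2,3-dimethyl pattern without being touched.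

Step 18
Reactants: 29 methyl (2R)-2-{[(1R,3S)-2,2-dimethyl-3-(prop-1-en-2-yl)cyclobutyl]methyl}-5-methyl-2-[(2R,3R)-2,3,6-trimethyl-4-oxo-3,4-dihydro-2H-pyran-5-carbonyl]hex-4-enoate
Product: 30 (2R,3R,6R)-6-{[(1R,3S)-2,2-dimethyl-3-(prop-1-en-2-yl)cyclobutyl]methyl}-5-hydroxy-2,3-dimethyl-6-(3-methylbut-2-en-1-yl)-2,3-dihydro-4H-chromene-4,7(6H)-dione
Conditions: KOtBu (2.2 equiv), THF, −20 to 0 °C; then cold 0.5 M HCl
Reagents that add atoms: none
Why: Dieckmann-type Claisen condensation: the 6-methyl group, vinylogous to both carbonyls, is the most acidic site and its carbanion attacks the methyl ester on the quaternary carbon (6-exo-trig, C7–C8 bond), as in lateral Claisen condensations of 2-methyl-4-pyranones; the product is trapped as its vinylogous-acid anion, which drives the reaction and shields ring B from base, and C6 cannot epimerise because it has no hydrogen.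

Step 19
Reactants: 30 (2R,3R,6R)-6-{[(1R,3S)-2,2-dimethyl-3-(prop-1-en-2-yl)cyclobutyl]methyl}-5-hydroxy-2,3-dimethyl-6-(3-methylbut-2-en-1-yl)-2,3-dihydro-4H-chromene-4,7(6H)-dione; 31 (E)-cinnamaldehyde
Product: 32 (3S)-3-[(2R,3R,6R)-6-{[(1R,3S)-2,2-dimethyl-3-(prop-1-en-2-yl)cyclobutyl]methyl}-5-hydroxy-2,3-dimethyl-6-(3-methylbut-2-en-1-yl)-4,7-dioxo-3,4,6,7-tetrahydro-2H-chromen-8-yl]-3-phenylpropanal
Conditions: (S)-2-[diphenyl(trimethylsilyloxy)methyl]pyrrolidine (20 mol %), CH2Cl2, 0 °C to rt
Reagents that add atoms: none
Why: Iminium-catalysed Michael addition of a cyclic vinylogous acid to an enal, the reaction type established for 4-hydroxycoumarins and cyclic 1,3-diones: C8 is the only nucleophilic carbon of 30, and the diarylsilyloxymethyl group shields one face of the s-trans (E)-iminium ion so that C8 adds to the other, which should give the S benzylic centre under catalyst control; the adduct may rest as a lactol, which does not affect step 20.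

Step 20
Reactants: 32 (3S)-3-[(2R,3R,6R)-6-{[(1R,3S)-2,2-dimethyl-3-(prop-1-en-2-yl)cyclobutyl]methyl}-5-hydroxy-2,3-dimethyl-6-(3-methylbut-2-en-1-yl)-4,7-dioxo-3,4,6,7-tetrahydro-2H-chromen-8-yl]-3-phenylpropanal
Product: 33 (3S)-3-[(2R,3R,6R)-6-{[(1R,3S)-2,2-dimethyl-3-(prop-1-en-2-yl)cyclobutyl]methyl}-5-hydroxy-2,3-dimethyl-6-(3-methylbut-2-en-1-yl)-4,7-dioxo-3,4,6,7-tetrahydro-2H-chromen-8-yl]-3-phenylpropanoic acid
Conditions: NaClO2, NaH2PO4, 2-methyl-2-butene (excess), tBuOH–H2O, 0 °C
Reagents that add atoms: sodium chlorite, [Na+].[O-]Cl=O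
Why: Pinnick oxidation turns the aldehyde into the acid under buffered conditions that do not epimerise the benzylic centre; the alkene scavenger removes hypochlorous acid before it can reach the prenyl and isopropenyl groups.

## Compound list

1 | isobutyryl chloride | CC(C)C(Cl)=O | starting material
2 | (2R,5R)-2,5-dimethylpyrrolidine | C[C@@H]1CC[C@@H](C)N1 | starting material
3 | 1-[(2R,5R)-2,5-dimethylpyrrolidin-1-yl]-2-methylpropan-1-one | CC(C)C(=O)N1[C@H](C)CC[C@H]1C | intermediate
4 | allyl benzyl ether | C=CCOCc1ccccc1 | starting material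
5 | (2R,5R)-2,5-dimethyl-1-(2-methylprop-1-en-1-ylidene)pyrrolidin-1-ium triflate (keteniminium triflate, not isolated) | CC(C)=C=[N+]1[C@H](C)CC[C@H]1C.[O-]S(=O)(=O)C(F)(F)F | intermediate
6 | (2R,5R)-1-{(3S)-3-[(benzyloxy)methyl]-2,2-dimethylcyclobutylidene}-2,5-dimethylpyrrolidin-1-ium triflate (cyclobutaniminium triflate, not isolated) | C[C@@H]1CC[C@@H](C)[N+]1=C1C[C@H](COCc2ccccc2)C1(C)C.[O-]S(=O)(=O)C(F)(F)F | intermediate
7 | (3S)-3-[(benzyloxy)methyl]-2,2-dimethylcyclobutan-1-one | O=C1C[C@H](COCc2ccccc2)C1(C)C | intermediate
8 | (3S)-3-[(benzyloxy)methyl]-4,4-dimethylcyclobut-1-en-1-yl trifluoromethanesulfonate | O=S(=O)(OC1=C[C@H](COCc2ccccc2)C1(C)C)C(F)(F)F | intermediate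
9 | ({[(1S)-3-(1-ethoxyethenyl)-2,2-dimethylcyclobut-3-en-1-yl]methoxy}methyl)benzene (ethoxydiene, not isolated) | C=C(OCC)C1=C[C@H](COCc2ccccc2)C1(C)C | intermediate
10 | 1-{(3S)-3-[(benzyloxy)methyl]-4,4-dimethylcyclobut-1-en-1-yl}ethan-1-one | CC(=O)C1=C[C@H](COCc2ccccc2)C1(C)C | intermediate
11 | 1-[(1R,3S)-3-(hydroxymethyl)-2,2-dimethylcyclobutyl]ethan-1-one | CC(=O)[C@@H]1C[C@H](CO)C1(C)C | intermediate
12 | [(1S,3S)-2,2-dimethyl-3-(prop-1-en-2-yl)cyclobutyl]methanol | C=C(C)[C@@H]1C[C@H](CO)C1(C)C | intermediate
13 | (1S,3S)-1-(iodomethyl)-2,2-dimethyl-3-(prop-1-en-2-yl)cyclobutane | C=C(C)[C@@H]1C[C@H](C[I])C1(C)C | intermediate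
14 | methyl acetoacetate | CC(=O)CC(=O)OC | starting material
15 | methyl 2-{[(1R,3S)-2,2-dimethyl-3-(prop-1-en-2-yl)cyclobutyl]methyl}-3-oxobutanoate (both C2 epimers) | C=C(C)[C@@H]1C[C@H](CC(C(C)=O)C(=O)OC)C1(C)C | intermediate
16 | tert-butyl D-valinate [tert-butyl (2R)-2-amino-3-methylbutanoate] | CC(C)[C@@H](N)C(=O)OC(C)(C)C | starting material
17 | methyl (2Z)-3-{[(2R)-1-tert-butoxy-3-methyl-1-oxobutan-2-yl]amino}-2-{[(1R,3S)-2,2-dimethyl-3-(prop-1-en-2-yl)cyclobutyl]methyl}but-2-enoate | C=C(C)[C@@H]1C[C@H](C/C(C(=O)OC)=C(\C)N[C@H](C(C)C)C(=O)OC(C)(C)C)C1(C)C | intermediate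
18 | prenyl bromide (1-bromo-3-methylbut-2-ene) | CC(C)=CCBr | starting material
19 | imine of ketone 20 with tert-butyl D-valinate, C=N at the acetyl carbon (imino ester, not isolated) | C=C(C)[C@@H]1C[C@H](C[C@@](CC=C(C)C)(C(=O)OC)C(C)=N[C@H](C(C)C)C(=O)OC(C)(C)C)C1(C)C | intermediate
20 | methyl (2R)-2-acetyl-2-{[(1R,3S)-2,2-dimethyl-3-(prop-1-en-2-yl)cyclobutyl]methyl}-5-methylhex-4-enoate | C=C(C)[C@@H]1C[C@H](C[C@@](CC=C(C)C)(C(=O)OC)C(C)=O)C1(C)C | intermediate
21 | methyl (3R)-3-hydroxybutanoate | C[C@@H](O)CC(=O)OC | starting material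
22 | methyl (2R,3R)-3-hydroxy-2-methylbutanoate | O[C@H](C)[C@@H](C)C(=O)OC | intermediate
23 | methyl (2R,3R)-3-[(tert-butyldimethylsilyl)oxy]-2-methylbutanoate | CC(C)(C)[Si](C)(C)O[C@H](C)[C@@H](C)C(=O)OC | intermediate
24 | (2R,3R)-3-[(tert-butyldimethylsilyl)oxy]-2-methylbutanal | CC(C)(C)[Si](C)(C)O[C@H](C)[C@@H](C)C=O | intermediate
25 | methyl (2R)-2-{(4S,5R)-5-[(tert-butyldimethylsilyl)oxy]-3-hydroxy-4-methylhexanoyl}-2-{[(1R,3S)-2,2-dimethyl-3-(prop-1-en-2-yl)cyclobutyl]methyl}-5-methylhex-4-enoate (both carbinol epimers) | C=C(C)[C@@H]1C[C@H](C[C@@](CC=C(C)C)(C(=O)OC)C(=O)CC(O)[C@H](C)[C@@H](C)O[Si](C)(C)C(C)(C)C)C1(C)C | intermediate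
26 | methyl (2R)-2-{(4R,5R)-5-[(tert-butyldimethylsilyl)oxy]-4-methyl-3-oxohexanoyl}-2-{[(1R,3S)-2,2-dimethyl-3-(prop-1-en-2-yl)cyclobutyl]methyl}-5-methylhex-4-enoate | C=C(C)[C@@H]1C[C@H](C[C@@](CC=C(C)C)(C(=O)OC)C(=O)CC(=O)[C@H](C)[C@@H](C)O[Si](C)(C)C(C)(C)C)C1(C)C | intermediate
27 | methyl (2R)-2-{(4R,5R)-2-acetyl-5-[(tert-butyldimethylsilyl)oxy]-4-methyl-3-oxohexanoyl}-2-{[(1R,3S)-2,2-dimethyl-3-(prop-1-en-2-yl)cyclobutyl]methyl}-5-methylhex-4-enoate | C=C(C)[C@@H]1C[C@H](C[C@@](CC=C(C)C)(C(=O)OC)C(=O)C(C(C)=O)C(=O)[C@H](C)[C@@H](C)O[Si](C)(C)C(C)(C)C)C1(C)C | intermediate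
28 | methyl (2R)-2-[(4R,5R)-2-acetyl-5-hydroxy-4-methyl-3-oxohexanoyl]-2-{[(1R,3S)-2,2-dimethyl-3-(prop-1-en-2-yl)cyclobutyl]methyl}-5-methylhex-4-enoate (hydroxy triketone, not isolated) | C=C(C)[C@@H]1C[C@H](C[C@@](CC=C(C)C)(C(=O)OC)C(=O)C(C(C)=O)C(=O)[C@H](C)[C@@H](C)O)C1(C)C | intermediate
29 | methyl (2R)-2-{[(1R,3S)-2,2-dimethyl-3-(prop-1-en-2-yl)cyclobutyl]methyl}-5-methyl-2-[(2R,3R)-2,3,6-trimethyl-4-oxo-3,4-dihydro-2H-pyran-5-carbonyl]hex-4-enoate | C=C(C)[C@@H]1C[C@H](C[C@@](CC=C(C)C)(C(=O)OC)C(=O)C2=C(C)O[C@H](C)[C@@H](C)C2=O)C1(C)C | intermediate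
30 | (2R,3R,6R)-6-{[(1R,3S)-2,2-dimethyl-3-(prop-1-en-2-yl)cyclobutyl]methyl}-5-hydroxy-2,3-dimethyl-6-(3-methylbut-2-en-1-yl)-2,3-dihydro-4H-chromene-4,7(6H)-dione | C=C(C)[C@@H]1C[C@H](C[C@@]2(CC=C(C)C)C(=O)C=C3O[C@H](C)[C@@H](C)C(=O)C3=C2O)C1(C)C | intermediate
31 | (E)-cinnamaldehyde | O=C/C=C/c1ccccc1 | starting material
32 | (3S)-3-[(2R,3R,6R)-6-{[(1R,3S)-2,2-dimethyl-3-(prop-1-en-2-yl)cyclobutyl]methyl}-5-hydroxy-2,3-dimethyl-6-(3-methylbut-2-en-1-yl)-4,7-dioxo-3,4,6,7-tetrahydro-2H-chromen-8-yl]-3-phenylpropanal | C=C(C)[C@@H]1C[C@H](C[C@@]2(CC=C(C)C)C(=O)C([C@@H](CC=O)c3ccccc3)=C3O[C@H](C)[C@@H](C)C(=O)C3=C2O)C1(C)C | intermediate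
33 | (3S)-3-[(2R,3R,6R)-6-{[(1R,3S)-2,2-dimethyl-3-(prop-1-en-2-yl)cyclobutyl]methyl}-5-hydroxy-2,3-dimethyl-6-(3-methylbut-2-en-1-yl)-4,7-dioxo-3,4,6,7-tetrahydro-2H-chromen-8-yl]-3-phenylpropanoic acid | C=C(C)[C@@H]1C[C@H](C[C@@]2(CC=C(C)C)C(=O)C([C@@H](CC(=O)O)c3ccccc3)=C3O[C@H](C)[C@@H](C)C(=O)C3=C2O)C1(C)C | target

## Step count and least certain steps

Total: 20 steps. Longest linear sequence: 17 steps (steps 1–10 and 14–20); steps 11–13 form a three-step side branch.

**Step 2 (key step).** The most likely failure is weak enantioface discrimination. The alkene is monosubstituted and its one substituent is small, flexible and far from the auxiliary. Conversion may also be slow, because the allylic oxygen lowers the nucleophilicity of the alkene and the keteniminium ion is fully substituted. Any minor enantiomer would become a diastereomer after step 10 and should be removable there, but a poor ratio would waste material. The fallback gives up the cycloaddition for the chiral pool. It sets out from no numbered compound and replaces steps 1–6. Commercial (1S,5S)-(−)-verbenone F1 is cleaved with RuCl3 (cat.) and NaIO4 to (1S,3R)-3-acetyl-2,2-dimethylcyclobutane-1-carboxylic acid F2, with loss of one carbon. Wittig methylenation of the keto acid (Ph3PCH3Br, KOtBu, excess) gives (1S,3S)-2,2-dimethyl-3-(prop-1-en-2-yl)cyclobutane-1-carboxylic acid F3. LiAlH4 reduction returns to the route at 12.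

**Step 10.** The most likely failure is erosion of facial selectivity. The bulky, β-branched cyclobutylmethyl group on the enamine carbon may distort the lithium chelate on which the model rests, and N-alkylation by the reactive allylic bromide may compete. The fallback sets out from 15 and returns at 20. Unselective prenylation of 15 (K2CO3, 18, acetone) gives 20 together with its C2 epimer, methyl (2S)-2-acetyl-2-{[(1R,3S)-2,2-dimethyl-3-(prop-1-en-2-yl)cyclobutyl]methyl}-5-methylhex-4-enoate F4. Because ring C is already a single enantiomer, the two are diastereomers and are separated by chromatography, at the cost of half the material.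

**Step 17.** Two processes may compete with the wanted closure. The hemiketal may collapse by C–C cleavage, transferring the acetyl group from carbon to the hydroxyl (retro-Claisen). Alternatively the hydroxyl or an enol oxygen may add to the other ketone or to the ester. The fallback sets out from 26 and returns at 29, and fixes the position of the ring oxygen by construction. Knoevenagel condensation of 26 with acetaldehyde (piperidinium acetate) gives the ethylidene diketone F5. Desilylation with HF·pyridine lets the hydroxyl add to the only available β-carbon (oxa-Michael addition), giving the tetrahydropyranone F6. Dehydrogenation of this cyclic β-diketone with DDQ then gives 29.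

**Step 19.** The most likely failure is low conversion or weak catalyst control. The nucleophile is a hindered, strongly acidic vinylogous acid that can tie up the amine as its salt, and a reversible addition would erode the ratio at the benzylic centre. The fallback sets out from 30 and returns at 33, omitting 32. Michael addition of 30 to 5-benzylidene-2,2-dimethyl-1,3-dioxane-4,6-dione gives the Meldrum's acid adduct F7 as a mixture at the benzylic carbon. Heating F7 in aqueous pyridine brings about hydrolysis and decarboxylation to 33 and its (3R)-epimer F8, which are separated by chromatography. Stereocontrol is traded for a more electrophilic acceptor.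

**Step 8.** The most likely failure is slow substitution. The iodide is primary but β-branched and sits next to the quaternary ring carbon, so elimination or O-alkylation may take over on heating. The fallback sets out from 12 and returns at 15, replacing substitution by condensation and reduction. Dess–Martin oxidation of 12 gives (1S,3S)-2,2-dimethyl-3-(prop-1-en-2-yl)cyclobutane-1-carbaldehyde F9, used at once to limit epimerisation. Knoevenagel condensation with 14 gives the alkylidene acetoacetate F10. Conjugate reduction with Hantzsch ester gives 15.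

## Further compounds

F1 | step 2 | (1S,5S)-(−)-verbenone [(1S,5S)-4,6,6-trimethylbicyclo[3.1.1]hept-3-en-2-one] | CC1=CC(=O)[C@H]2C[C@@H]1C2(C)C
F2 | step 2 | (1S,3R)-3-acetyl-2,2-dimethylcyclobutane-1-carboxylic acid | CC(=O)[C@@H]1C[C@H](C(=O)O)C1(C)C
F3 | step 2 | (1S,3S)-2,2-dimethyl-3-(prop-1-en-2-yl)cyclobutane-1-carboxylic acid | C=C(C)[C@@H]1C[C@H](C(=O)O)C1(C)C
F4 | step 10 | methyl (2S)-2-acetyl-2-{[(1R,3S)-2,2-dimethyl-3-(prop-1-en-2-yl)cyclobutyl]methyl}-5-methylhex-4-enoate | C=C(C)[C@@H]1C[C@H](C[C@](CC=C(C)C)(C(=O)OC)C(C)=O)C1(C)C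
F5 | step 17 | methyl (2R)-2-{(4R,5R)-5-[(tert-butyldimethylsilyl)oxy]-2-ethylidene-4-methyl-3-oxohexanoyl}-2-{[(1R,3S)-2,2-dimethyl-3-(prop-1-en-2-yl)cyclobutyl]methyl}-5-methylhex-4-enoate (E/Z mixture) | C=C(C)[C@@H]1C[C@H](C[C@@](CC=C(C)C)(C(=O)OC)C(=O)C(=CC)C(=O)[C@H](C)[C@@H](C)O[Si](C)(C)C(C)(C)C)C1(C)C
F6 | step 17 | methyl (2R)-2-{[(1R,3S)-2,2-dimethyl-3-(prop-1-en-2-yl)cyclobutyl]methyl}-5-methyl-2-[(2R,3R)-2,3,6-trimethyl-4-oxooxane-5-carbonyl]hex-4-enoate (mixture at C5 and C6 of the oxane) | C=C(C)[C@@H]1C[C@H](C[C@@](CC=C(C)C)(C(=O)OC)C(=O)C2C(C)O[C@H](C)[C@@H](C)C2=O)C1(C)C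
F7 | step 19 | 5-{[(2R,3R,6R)-6-{[(1R,3S)-2,2-dimethyl-3-(prop-1-en-2-yl)cyclobutyl]methyl}-5-hydroxy-2,3-dimethyl-6-(3-methylbut-2-en-1-yl)-4,7-dioxo-3,4,6,7-tetrahydro-2H-chromen-8-yl](phenyl)methyl}-2,2-dimethyl-1,3-dioxane-4,6-dione (both benzylic epimers) | C=C(C)[C@@H]1C[C@H](C[C@@]2(CC=C(C)C)C(=O)C(C(c3ccccc3)C3C(=O)OC(C)(C)OC3=O)=C3O[C@H](C)[C@@H](C)C(=O)C3=C2O)C1(C)C
F8 | step 19 | (3R)-3-[(2R,3R,6R)-6-{[(1R,3S)-2,2-dimethyl-3-(prop-1-en-2-yl)cyclobutyl]methyl}-5-hydroxy-2,3-dimethyl-6-(3-methylbut-2-en-1-yl)-4,7-dioxo-3,4,6,7-tetrahydro-2H-chromen-8-yl]-3-phenylpropanoic acid | C=C(C)[C@@H]1C[C@H](C[C@@]2(CC=C(C)C)C(=O)C([C@H](CC(=O)O)c3ccccc3)=C3O[C@H](C)[C@@H](C)C(=O)C3=C2O)C1(C)C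
F9 | step 8 | (1S,3S)-2,2-dimethyl-3-(prop-1-en-2-yl)cyclobutane-1-carbaldehyde | C=C(C)[C@@H]1C[C@H](C=O)C1(C)C
F10 | step 8 | methyl 2-acetyl-3-[(1R,3S)-2,2-dimethyl-3-(prop-1-en-2-yl)cyclobutyl]prop-2-enoate (E/Z mixture) | C=C(C)[C@@H]1C[C@H](C=C(C(C)=O)C(=O)OC)C1(C)C
A1 | alternative 1 | (2E,4Z)-2-methoxy-4-[(trimethylsilyl)oxy]hexa-2,4-diene | C/C=C(\O[Si](C)(C)C)/C=C(\C)OC
A2 | alternative 1 | acetaldehyde | CC=O
A3 | alternative 1 | (2R,3R)-2,3,6-trimethyl-2,3-dihydro-4H-pyran-4-one | CC1=CC(=O)[C@H](C)[C@@H](C)O1
A4 | alternative 2 | dimethyl 2,2-bis(3-methylbut-2-en-1-yl)malonate | COC(=O)C(CC=C(C)C)(CC=C(C)C)C(=O)OC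
A5 | alternative 2 | isoprene | C=CC(C)=C
A6 | alternative 2 | dimethyl 2-{[(1R,3S)-2,2-dimethyl-3-(prop-1-en-2-yl)cyclobutyl]methyl}-2-(3-methylbut-2-en-1-yl)malonate | C=C(C)[C@@H]1C[C@H](CC(CC=C(C)C)(C(=O)OC)C(=O)OC)C1(C)C
A7 | alternative 3 | methyl (2R)-2-(chlorocarbonyl)-2-{[(1R,3S)-2,2-dimethyl-3-(prop-1-en-2-yl)cyclobutyl]methyl}-5-methylhex-4-enoate | C=C(C)[C@@H]1C[C@H](C[C@@](C(=O)OC)(CC=C(C)C)C(Cl)=O)C1(C)C
A8 | alternative 3 | (2R,3R,6R)-6-{[(1R,3S)-2,2-dimethyl-3-(prop-1-en-2-yl)cyclobutyl]methyl}-5-hydroxy-2,3-dimethyl-6-(3-methylbut-2-en-1-yl)-2,3-dihydro-4H-chromene-4,7(6H)-dione | C=C(C)[C@@H]1C[C@H](C[C@@]2(CC=C(C)C)C(=O)C=C3O[C@H](C)[C@@H](C)C(=O)C3=C2O)C1(C)C
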